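**Retrosynthetic overview**
- The strategy rests on ring A, the phenol ring (C1 OH, C2 aryl ether oxygen, C3 and C4 H, C5 and C6 Br). It is read as an aromatized 4-aryloxycyclohexane-1,3-dione: the carbonyl beside the aryloxy carbon is the future C1–OH, the far carbonyl the future C5–Br, and the CH2 between them the future C6–Br.
- Ring A is cut at C2–C3 (Michael bond) and C5–C6 (Claisen bond), giving an aryloxyacetone and methyl acrylate; the aryloxyacetone comes from 2,4-dibromophenol and chloroacetone.
- Ring B (2,4-dibromophenyl) and the diaryl ether oxygen are bought in with the phenol, so no bromine is placed by aromatic substitution.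
- Ring order: ring B is present from the start; ring A is the only ring formed (step 2), is brominated through carbonyl chemistry (steps 3 and 4) and is aromatized last (step 5).

Key step: step 2

Remark on the chemistry: the target is achiral. The one stereocenter carried by the ring A intermediates (the aryloxy-bearing carbon) is racemic and disappears on aromatization. The 2-bromo dione is drawn as its diketo tautomer although it should exist largely as the enol.

**Route**

Step 1
Reactants: 1 2,4-dibromophenol; 2 chloroacetone
Product: 3 1-(2,4-dibromophenoxy)propan-2-one
Conditions: K2CO3, KI (cat.), acetone, reflux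
Reagents that add atoms: none
Why: Williamson ether synthesis; the acidic dibromophenol is fully deprotonated by K2CO3 and the alpha-halo ketone is a highly reactive SN2 electrophile, with iodide exchange accelerating the displacement.

Step 2
Reactants: 3 1-(2,4-dibromophenoxy)propan-2-one; 4 methyl acrylate
Product: 6 4-(2,4-dibromophenoxy)cyclohexane-1,3-dione (racemic), via Michael adduct keto ester 5 (not isolated)
Conditions: t-BuOK (2.2 equiv), THF, −10 °C, slow addition of 4 (1.0 equiv), then rt; aq. HCl
Reagents that add atoms: none
Why: tert-Butoxide deprotonates 3 at the aryloxy-bearing methylene, the enolate adds 1,4 to methyl acrylate to give keto ester 5, and the methyl ketone enolate of 5 then attacks the ester carbonyl and expels methoxide, the Claisen equilibrium being pulled forward by irreversible deprotonation of the 1,3-dione. The closest known reaction type is the consecutive Michael–Claisen annulation of substituted acetones with acrylates to 4-substituted cyclohexane-1,3-diones. Ring A closes by a 6-exo-trig acyl substitution (Dieckmann-type), and the alternative closure from the other alpha-carbon would give a four-membered ring and does not compete. The single new stereocenter, the aryloxy-bearing carbon, forms without control, is racemic and is erased in step 5. The step needs conjugate addition at OCH2 and not at CH3, and one addition and not two. The first is secured by the inductive acidification of the OCH2 position by the aryloxy oxygen (the thermodynamic enolate), the second by slow addition of one equivalent of acrylate at low temperature so that cyclization outruns a second addition.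

Step 3
Reactants: 6 4-(2,4-dibromophenoxy)cyclohexane-1,3-dione
Product: 7 2-bromo-4-(2,4-dibromophenoxy)cyclohexane-1,3-dione (racemic)
Conditions: NBS (1.0 equiv), MeCN, 0 °C to rt
Reagents that add atoms: N-bromosuccinimide, O=C1CCC(=O)N1Br
Why: Electrophilic alpha-bromination of an enolized 1,3-dione at the doubly activated carbon between the carbonyls, which is far more nucleophilic than the other alpha-positions or the deactivated dibromoaryl ether ring; one equivalent avoids the 2,2-dibromide.

Step 4
Reactants: 7 2-bromo-4-(2,4-dibromophenoxy)cyclohexane-1,3-dione
Product: 8 2,3-dibromo-6-(2,4-dibromophenoxy)cyclohex-2-en-1-one (racemic)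
Conditions: (COBr)2, DMF (cat.), CH2Cl2, 0 °C to rt
Reagents that add atoms: oxalyl bromide, O=C(Br)C(=O)Br
Why: Vilsmeier-type formation of a vinylogous acid bromide from a cyclic 1,3-dione: the enol oxygen remote from the aryloxy carbon, which is less hindered and less inductively deactivated, attacks the bromoiminium salt, and bromide replaces the activated oxygen by conjugate addition–elimination, so the carbonyl beside the aryloxy carbon is kept.

Step 5
Reactants: 8 2,3-dibromo-6-(2,4-dibromophenoxy)cyclohex-2-en-1-one
Product: 11 2,3-dibromo-6-(2,4-dibromophenoxy)phenol, via alpha-bromo ketone 9 (not isolated), via cyclohexadienone 10 (not isolated)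
Conditions: LiN(SiMe3)2 (1.05 equiv), THF, −78 °C; NBS (1.0 equiv), −78 °C; DBU (2 equiv), −78 °C to rt; aq. HCl
Reagents that add atoms: none
Why: Kinetic alpha-prime deprotonation at the aryloxy-acidified C6–H gives a cross-conjugated enolate that NBS brominates at carbon (enolate alpha-bromination), DBU removes HBr across C6–C5 (dehydrobromination), and the resulting cyclohexa-2,5-dienone tautomerizes to the phenol; a bromide placed at C4 through a dienolate would lose HBr to the same phenol.

**Compound list**
1 | 2,4-dibromophenol | Oc1ccc(Br)cc1Br | starting material
2 | chloroacetone | CC(=O)CCl | starting material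
3 | 1-(2,4-dibromophenoxy)propan-2-one | CC(=O)COc1ccc(Br)cc1Br | intermediate
4 | methyl acrylate | C=CC(=O)OC | starting material
5 | methyl 4-(2,4-dibromophenoxy)-5-oxohexanoate (racemic, not isolated) | COC(=O)CCC(Oc1ccc(Br)cc1Br)C(C)=O | intermediate
6 | 4-(2,4-dibromophenoxy)cyclohexane-1,3-dione (racemic) | O=C1CCC(Oc2ccc(Br)cc2Br)C(=O)C1 | intermediate
7 | 2-bromo-4-(2,4-dibromophenoxy)cyclohexane-1,3-dione (racemic) | O=C1CCC(Oc2ccc(Br)cc2Br)C(=O)C1Br | intermediate
8 | 2,3-dibromo-6-(2,4-dibromophenoxy)cyclohex-2-en-1-one (racemic) | O=C1C(Oc2ccc(Br)cc2Br)CCC(Br)=C1Br | intermediate
9 | 2,3,6-tribromo-6-(2,4-dibromophenoxy)cyclohex-2-en-1-one (racemic, not isolated) | O=C1C(Br)(Oc2ccc(Br)cc2Br)CCC(Br)=C1Br | intermediate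
10 | 2,3-dibromo-6-(2,4-dibromophenoxy)cyclohexa-2,5-dien-1-one (not isolated) | O=C1C(Oc2ccc(Br)cc2Br)=CCC(Br)=C1Br | intermediate
11 | 2,3-dibromo-6-(2,4-dibromophenoxy)phenol | Oc1c(Oc2ccc(Br)cc2Br)ccc(Br)c1Br | target

Total step count: 5. Longest linear sequence: 5 steps (from 2,4-dibromophenol).

**Steps most likely to fail**

Step 2. The conjugate addition may start from the methyl side of the ketone, a second acrylate may add before ring closure, or the acrylate may oligomerize under the strong base. The fallback fixes the Michael bond in a bought chain and keeps only the Claisen closure. It sets out from 1 and returns at 6. Commercial methyl 5-oxohexanoate F1 is brominated at its more substituted alpha-carbon (Br2, AcOH, HBr cat., rt) to methyl 4-bromo-5-oxohexanoate F2. Phenol 1 displaces the bromide (K2CO3, acetone, rt) to give keto ester 5, now isolated. Ring A is then closed with t-BuOK in THF at 0 °C to give 6.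

Step 4. The bromoiminium salt may activate the enol oxygen beside the aryloxy carbon, which would place the vinyl bromide on the wrong carbon and lead to a regioisomeric phenol. The fallback separates oxygen activation from bromide delivery. It sets out from 7 and returns at 8. Kinetic O-sulfonylation (Tf2O, 2,6-lutidine, CH2Cl2, −78 °C) at the less hindered oxygen should give 2-bromo-3-oxo-4-(2,4-dibromophenoxy)cyclohex-1-en-1-yl trifluoromethanesulfonate F3, which can be freed of any regioisomer by chromatography. LiBr in acetone at reflux then exchanges the triflate for bromide by conjugate addition–elimination to give 8.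

Step 5. Enolization may occur toward C4 with bromination at C2, the amide base may add to the beta-bromo enone, or the phenoxide formed may be brominated again at its free para position. The fallback avoids both the enolate and an electrophilic bromine source. It sets out from 8 and returns at 11. Direct dehydrogenation with DDQ and catalytic TsOH in dioxane at reflux removes hydride from the enol or dienol of 8; either regiochemistry leads through a cyclohexadienone such as 10 to phenol 11.

**Further compounds**
F1 | step 2 | methyl 5-oxohexanoate | CC(=O)CCCC(=O)OC
F2 | step 2 | methyl 4-bromo-5-oxohexanoate (racemic) | CC(=O)C(Br)CCC(=O)OC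
F3 | step 4 | 2-bromo-3-oxo-4-(2,4-dibromophenoxy)cyclohex-1-en-1-yl trifluoromethanesulfonate (racemic) | O=C1C(Oc2ccc(Br)cc2Br)CCC(OS(=O)(=O)C(F)(F)F)=C1Br
F0 | step 5 | none | none
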